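## Structural features

The target is a γ-butyrolactone (ring atoms O1, C2 carbonyl, C3, C4, C5) in which C3 carries an exocyclic methylene, C4 a free carboxylic acid and C5 an unbranched thirteen-carbon chain (C1' to C13') ending in a primary acetate. C4 (S) and C5 (R) are neighbouring stereocentres with carboxyl and chain trans on the ring; in the tetrahydrofuran numbering used for the compound names below, lactone C5 is C2 and lactone C4 is C3, so the target is (2R,3S). The alpha-methylene lactone is a Michael acceptor, and its double bond can slip into the ring, into conjugation with the C4 carboxyl, once a base removes the C4 hydrogen, which would also erase C4. The primary acetate does not survive alkoxide, the lactone opens in hydroxide, and the free acid rules out organometallic reagents unless it is masked. The real difficulty is the order of events: C5 must be set trans to C4 without any base that epimerises C4, and the methylene must be introduced late by chemistry that is hostile to an acetate. The feature exploited is that the ring O1-C2-C3-C4-C5 with its C4 carboxyl is the γ-lactone of (2R,3S)-isocitric acid, whose C4 already has the arrangement of the target and whose second carboxyl sits on C5, exactly where the C5-C1' bond is needed. In the natural lactone this C5 carboxyl is cis to the C4 carboxyl, so it must be exchanged for the chain with inversion of the relative configuration, which a planar C5 radical stabilised by O1 allows.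

## Logic of the disconnections

19 to 18: the acyl-oxygen bond of the terminal acetate is cut. An acetate is not expected to pass through the methoxide-rich carboxylation at 130 °C that precedes the methylene, so it is put on last. This removes the only base-labile spectator from every earlier step. The forward acylation must tell the primary alcohol from the ring carboxyl and must not supply a base that moves the exocyclic alkene.

18 to 16 (through 17): the exocyclic C3=CH2 bond is cut, removing one carbon. The coupling product offers only a lactone CH2 at C3, and carboxylation followed by Mannich condensation and decarboxylation adds one carbon there without a strong base at C4. The gain is that 16 has no Michael acceptor. The forward step must carboxylate C3 beside a free acid and a free alcohol, and 17 must not lose CO2 before the iminium ion is offered.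

16 to 15: the oxygen-tert-butyl and oxygen-silicon bonds are cut. Both groups are acid-labile, so one acid treatment unveils acid and alcohol with no base. The gain is that neither 15 nor the fragments that make it carry an acidic proton, so an organozinc reagent can be used. The demand is only that the lactone survives acid.

15 to 14 and 6: the C5-C1' bond is cut. It is the only bond that joins chain and ring, and cutting it leaves a carboxyl-derived group on C5, which turns the ring fragment into a chiral-pool derivative. All thirteen chain carbons then arrive in one piece and C4 is bought. The forward step must join two sp3 carbons at an oxygen-bearing secondary centre, trans to the C4 ester, whatever the configuration of C5 in 14.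

14 to 12 and 13: the acyl-oxygen bond of the active ester is cut. This is a routine carbodiimide esterification, and it requires that the C5 carboxyl of 12 is the only free acid.

12 to 11 to 10 to 9: the two carboxyls are told apart. In 9 they are tied as a cyclic anhydride whose C5-side carbonyl is the more electrophilic. An alcohol enters there irreversibly (10), the C4 acid is tert-butylated (11), and hydrogenolysis frees C5 (12). Opening 9 directly with 13 would be two steps shorter but is not chosen: an N-oxy ester beside a free cis carboxylate is an activated acyl donor with an internal nucleophile, so that opening would be reversible and would drift toward the isomer in which the stronger C5 acid is free.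

9 to 7 (through 8): the anhydride and lactone carbon-oxygen bonds are cut, that is, two dehydrations are undone. 7 is the commercial enantiopure salt. The forward steps use acid only, so C4 is not touched.

6 to 4 (through 5) to 3 to 2 to 1: the carbon-zinc, oxygen-silicon and carbon-bromine bonds are cut and the two alcohols are traced back to carboxyls. The chain is a symmetric C13 diacid that is desymmetrised by monobromination of its diol. The demand is mono-functionalisation of 2 and a zinc reagent in which every chain is bound to a transferable position.

## Other disconnections considered

Alternative 1: The cut is the lactone O1-C2 bond and, behind it, a cyclopropane carbon-carbon bond. Ba(OH)2 in methanol is meant to strip the oxalyl group from the cyclopropanol oxygen of ethyl 2-(1-hydroxybut-3-en-1-yl)-3-[(methoxyoxalyl)oxy]cyclopropane-1-carboxylate A2. The freed alkoxide, flanked by the ester acceptor, breaks the three-membered ring in a retro-aldol sense, and the side-chain hydroxyl lactonises onto the ethyl ester to give (2R,3S)-2-allyl-5-oxotetrahydrofuran-3-carbaldehyde A1.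
- In favour: both stereocentres come from a catalytic asymmetric cyclopropanation of a furan and a substrate-controlled allylation, so either enantiomer is open. On this point the alternative is better than the chosen plan, which depends on the single natural enantiomer of 7.
- In favour: the formyl-bearing centre can equilibrate to trans. This thermodynamic control is at least the equal of the kinetic facial selectivity on which step 10 relies.
- Against: A1 carries only three chain carbons. The other ten must come from cross-metathesis with dodec-11-en-1-yl acetate A3 (second-generation Grubbs catalyst), then hydrogenation and oxidation of the aldehyde. A diazo ester and ozone are needed early.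
- Against: the methylene would still be installed by the same carboxylation sequence, with the same conflict with the acetate, so the two plans are equal there.
- Comparison: structurally the alternative builds ring and both centres where the chosen plan buys ring and one centre. Mechanistically it is a polar cascade against a nickel-radical coupling. In step economy it should be several steps longer in the linear sequence, because ring construction, chain extension and oxidation-state adjustment follow one another, whereas the chosen plan is convergent.

Alternative 2: The cut is C3-C4 of a tetrahydrofuran precursor. Cp2TiCl (trivalent titanium) should open the epoxide of (14R)-14-[(2R)-oxiran-2-yl]-14-(prop-2-yn-1-yloxy)tetradecyl acetate A5 homolytically at its inner carbon, the future C4. 5-exo-dig addition of this radical to the propargyl ether alkyne makes C3-C4, and quenching of the vinyl radical leaves the exocyclic methylene of [(2R,3R)-2-(13-acetoxytridecyl)-4-methylidenetetrahydrofuran-3-yl]methanol A4.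
- In favour: ring, methylene and the trans relationship arise in one step and no carboxylation is needed, so the acetate could be carried from the start. On this point the alternative is better than the chosen plan.
- Against: A4 is at the wrong oxidation level at two carbons. The ring CH2 next to oxygen must become the lactone carbonyl (allylic oxidation, typically with CrO3-based reagents) and the hydroxymethyl group the acid, both beside a sensitive allylic system.
- Against: C5 must come from a resolved or asymmetrically made epoxy alcohol, and the trans selectivity rests on the transition state of an open-chain radical, which is less predictable than attack on a preformed ring.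
- Comparison: the two plans are equal in using a carbon radical to set one centre relative to its neighbour (C4 relative to C5 there, C5 relative to C4 here). The step count should be comparable. The chosen plan avoids stoichiometric chromium and buys its stereocentre.

Alternative 3: The cut is C2-C3, between the carbonyl carbon and the alkene carbon. Bu3SnH and AIBN would abstract the phenylseleno group of O-[(3R,4R)-17-acetoxy-3-{[(tert-butyldimethylsilyl)oxy]methyl}heptadec-1-yn-4-yl] Se-phenyl carbonoselenoate A7. The alkoxycarbonyl radical adds 5-exo-dig to the alkyne, and hydrogen transfer gives (4R,5R)-5-(13-acetoxytridecyl)-4-{[(tert-butyldimethylsilyl)oxy]methyl}-3-methylidenedihydrofuran-2(3H)-one A6.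
- In favour: the most fragile motif is formed directly, at the final oxidation level of C2 and C3, under neutral conditions that an acetate tolerates. On this point the alternative is better than the chosen plan.
- In favour: both stereocentres are in place before the ring closes, so the key step carries no stereochemical risk, which is equal to or better than step 10.
- Against: that certainty is bought by an enantioselective synthesis of the anti-configured alcohol behind A7, with two adjacent centres and neither from the pool.
- Against: selenium and stoichiometric tin reagents are needed, and loss of CO2 from the alkoxycarbonyl radical is a possible leak.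
- Against: after the ring closure the silyl ether must be removed and the primary alcohol oxidised to the acid next to the Michael acceptor.
- Comparison: structurally it builds lactone C2 from a one-carbon unit where the chosen plan keeps the pool lactone intact. Both are radical processes, a tin chain against nickel catalysis. The overall length should be similar and probably not shorter, and the chosen plan is more convergent.

Key step: step 10

Remark on the chemistry: the commercial enantiopure isocitrate is taken to be the monopotassium salt, drawn with the alpha-hydroxy carboxyl ionised.

## Route

Step 1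
Reactants: 1 tridecanedioic acid
Product: 2 tridecane-1,13-diol
Conditions: BH3·SMe2 (3 equiv), THF, 0 °C to 65 °C; MeOH quench
Reagents that add atoms: none
Why: Borane reduction of a carboxylic acid: each carboxyl is reduced through its acyloxyborane to the primary alcohol, and the molecule has no other reducible group.

Step 2
Reactants: 2 tridecane-1,13-diol
Product: 3 13-bromotridecan-1-ol
Conditions: 48% aq. HBr (1.1 equiv), toluene, reflux
Reagents that add atoms: hydrogen bromide, Br
Why: Acid-mediated nucleophilic substitution (SN2 on the protonated alcohol); in the two-phase system the bromo alcohol moves into toluene, away from the aqueous acid, which should hold the reaction at the monobromide.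

Step 3
Reactants: 3 13-bromotridecan-1-ol
Product: 4 [(13-bromotridecyl)oxy](tert-butyl)dimethylsilane
Conditions: TBSCl, imidazole, CH2Cl2, rt
Reagents that add atoms: tert-butyldimethylsilyl chloride, CC(C)(C)[Si](C)(C)Cl
Why: Imidazole-promoted silylation of a primary alcohol (silyl ether protection); the ether tolerates magnesium, zinc and nickel and is later shed in acid together with the tert-butyl ester.

Step 4
Reactants: 4 [(13-bromotridecyl)oxy](tert-butyl)dimethylsilane
Product: 6 {13-[(tert-butyldimethylsilyl)oxy]tridecyl}zinc chloride, via Grignard reagent 5 (not isolated)
Conditions: Mg, I2 (cat.), THF, 45 °C; then ZnCl2 (1.05 equiv, 1 M in THF), LiCl (1.05 equiv), 0 °C to rt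
Reagents that add atoms: zinc chloride, Cl[Zn]Cl
Why: Grignard formation by magnesium insertion into the primary bromide, followed by transmetalation with one equivalent of ZnCl2, gives the monoalkylzinc chloride, the reagent class of the Negishi coupling, in which each chain sits on its own zinc atom. The silyl ether, unlike an ester, survives the Grignard stage, the slight excess of ZnCl2 leaves no free Grignard reagent, and LiCl keeps the reagent dissolved and more ready to transmetalate.

Step 5
Reactants: 7 potassium hydrogen (2R,3S)-isocitrate
Product: 9 (3aS,6aR)-tetrahydrofuro[3,4-b]furan-2,4,6-trione (cis-fused lactone anhydride), via lactone diacid 8 (not isolated)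
Conditions: 6 M HCl (1.05 equiv), evaporate, 100 °C, vacuum; then Ac2O, 80 °C; dry EtOAc, filter, concentrate
Reagents that add atoms: none
Why: Protonation frees the triacid, whose hydroxyl closes the γ-lactone on the CH2CO2H carboxyl on heating (lactonisation); acetic anhydride then dehydrates the two remaining cis carboxyls to the cis-fused cyclic anhydride (anhydride formation). Only acid is present, so neither stereocentre is touched.

Step 6
Reactants: 9 (3aS,6aR)-tetrahydrofuro[3,4-b]furan-2,4,6-trione
Product: 10 (2R,3S)-2-[(benzyloxy)carbonyl]-5-oxotetrahydrofuran-3-carboxylic acid
Conditions: BnOH (1.05 equiv), MeCN, 0 °C to 40 °C, no base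
Reagents that add atoms: benzyl alcohol, OCc1ccccc1
Why: Alcoholysis of an unsymmetrical cyclic anhydride: the carbonyl attached to lactone C5 is the more electrophilic because C5 bears the ring oxygen, as in alpha-acyloxysuccinic anhydrides, and because alkoxide is a poor leaving group the kinetically formed C5 ester cannot revert.

Step 7
Reactants: 10 (2R,3S)-2-[(benzyloxy)carbonyl]-5-oxotetrahydrofuran-3-carboxylic acid
Product: 11 2-benzyl 3-tert-butyl (2R,3S)-5-oxotetrahydrofuran-2,3-dicarboxylate
Conditions: Cl3CC(=NH)OtBu (2.5 equiv), CH2Cl2/cyclohexane, rt
Reagents that add atoms: tert-butyl 2,2,2-trichloroacetimidate, CC(C)(C)OC(=N)C(Cl)(Cl)Cl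
Why: Acid-promoted O-alkylation of a carboxylic acid with a trichloroacetimidate (the acid protonates the imidate and its carboxylate captures the tert-butyl cation); no base is present, so C4 stays as it is.

Step 8
Reactants: 11 2-benzyl 3-tert-butyl (2R,3S)-5-oxotetrahydrofuran-2,3-dicarboxylate
Product: 12 (2R,3S)-3-(tert-butoxycarbonyl)-5-oxotetrahydrofuran-2-carboxylic acid
Conditions: H2 (1 atm), Pd/C (10%), EtOAc, rt
Reagents that add atoms: none
Why: Hydrogenolysis of a benzyl ester over Pd/C under neutral conditions; tert-butyl ester and lactone are inert.

Step 9
Reactants: 12 (2R,3S)-3-(tert-butoxycarbonyl)-5-oxotetrahydrofuran-2-carboxylic acid; 13 N-hydroxyphthalimide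
Product: 14 3-tert-butyl 2-(1,3-dioxoisoindolin-2-yl) (2R,3S)-5-oxotetrahydrofuran-2,3-dicarboxylate
Conditions: DIC (1.1 equiv), DMAP (5 mol %), CH2Cl2, 0 °C to rt
Reagents that add atoms: none
Why: Carbodiimide-mediated (Steglich-type) esterification of the only free carboxyl gives the redox-active ester; the C5 hydrogen is the only acidic one and its configuration is of no consequence for the next step.

Step 10
Reactants: 14 3-tert-butyl 2-(1,3-dioxoisoindolin-2-yl) (2R,3S)-5-oxotetrahydrofuran-2,3-dicarboxylate; 6 {13-[(tert-butyldimethylsilyl)oxy]tridecyl}zinc chloride
Product: 15 tert-butyl (2R,3S)-2-{13-[(tert-butyldimethylsilyl)oxy]tridecyl}-5-oxotetrahydrofuran-3-carboxylate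
Conditions: NiCl2(glyme) (20 mol %), 2,2'-bipyridine (40 mol %), 6 (3 equiv), THF/DMF (3:2), rt; aq. NH4Cl
Reagents that add atoms: none
Why: Single-electron reduction of the N-acyloxyphthalimide of 14 by bipyridine-ligated low-valent nickel (generated from NiCl2(glyme) by 6) is followed by fragmentation: phthalimide anion and CO2 depart and a C5 radical remains, planar and stabilised by O1. An alkylnickel species formed by transmetalation from 6 captures this radical, and reductive elimination from the resulting trivalent nickel dialkyl forms C5-C1'. The closest known reaction type is the nickel-catalysed decarboxylative Negishi alkyl-alkyl coupling of N-hydroxyphthalimide esters with alkylzinc reagents, established for cyclic alpha-oxy acids, and the chloride-rich THF/DMF medium should raise 6 to a zincate that passes its alkyl group to nickel. No ring is closed. The one new stereocentre, C5, is controlled by C4: the tert-butoxycarbonyl group shields its own face of the flat radical, so nickel and then the chain enter from the opposite face and the chain should end up trans (2R,3S). Because the radical is planar, the cis arrangement of 14, or any C5 epimer formed on the way, converges on the same product. The step needs trans facial selectivity and chemoselectivity for the active ester; the first rests on the bulk of the C4 ester on a five-membered ring, the second on the low reactivity of an alkylzinc halide toward lactone, tert-butyl ester and silyl ether. C4 keeps its configuration because no base able to enolise the tert-butyl ester is present.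

Step 11
Reactants: 15 tert-butyl (2R,3S)-2-{13-[(tert-butyldimethylsilyl)oxy]tridecyl}-5-oxotetrahydrofuran-3-carboxylate
Product: 16 (2R,3S)-2-(13-hydroxytridecyl)-5-oxotetrahydrofuran-3-carboxylic acid
Conditions: TFA/CH2Cl2 (1:1), H2O (5 equiv), 0 °C to rt; then THF/aq. NaHCO3, rt; 1 M HCl
Reagents that add atoms: none
Why: Acidolysis: the tert-butyl ester loses the tert-butyl cation (AAL1 cleavage) and the primary silyl ether is hydrolysed by the wet acid, while the γ-lactone is stable; the bicarbonate stage cleaves any trifluoroacetate formed on the primary alcohol.

Step 12
Reactants: 16 (2R,3S)-2-(13-hydroxytridecyl)-5-oxotetrahydrofuran-3-carboxylic acid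
Product: 18 (2R,3S)-2-(13-hydroxytridecyl)-4-methylidene-5-oxotetrahydrofuran-3-carboxylic acid, via malonic-type diacid 17 (not isolated)
Conditions: MeOMgOCO2Me (2 M in DMF, 35 equiv), 130 °C, N2; cold 6 M HCl, EtOAc; then 37% aq. HCHO, PhNHMe, NaOAc, AcOH, rt
Reagents that add atoms: formaldehyde, C=O
Why: Stiles carboxylation followed by decarboxylative Mannich methylenation: the magnesium chelate of carboxylate and lactone enolate takes up CO2 at C3 (this CO2 unit is carried only by 17), and 17 condenses with the iminium ion from formaldehyde and N-methylaniline and loses CO2 and the amine to give the exocyclic alkene under weakly acidic conditions. The chain hydroxyl rides through as its magnesium alkoxide, whereas an acetate would be transesterified by the methoxide-rich reagent; C4 and C5 are not changed, trans being the stable arrangement.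

Step 13
Reactants: 18 (2R,3S)-2-(13-hydroxytridecyl)-4-methylidene-5-oxotetrahydrofuran-3-carboxylic acid
Product: 19 (2R,3S)-2-(13-acetoxytridecyl)-4-methylidene-5-oxotetrahydrofuran-3-carboxylic acid
Conditions: immobilised Candida antarctica lipase B, vinyl acetate (5 equiv), MTBE, 30 °C
Reagents that add atoms: vinyl acetate, C=COC(C)=O
Why: Lipase-catalysed transesterification with an enol ester, made irreversible by tautomerisation of the leaving group to acetaldehyde, acetylates the unhindered primary alcohol under neutral conditions. The hindered ring carboxyl is not activated and no base is present, so the exocyclic double bond should stay where it is.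

## Compound list

1 | tridecanedioic acid | OC(=O)CCCCCCCCCCCC(=O)O | starting material
2 | tridecane-1,13-diol | OCCCCCCCCCCCCCO | intermediate
3 | 13-bromotridecan-1-ol | OCCCCCCCCCCCCCBr | intermediate
4 | [(13-bromotridecyl)oxy](tert-butyl)dimethylsilane | CC(C)(C)[Si](C)(C)OCCCCCCCCCCCCCBr | intermediate
5 | {13-[(tert-butyldimethylsilyl)oxy]tridecyl}magnesium bromide (formed in the flask) | CC(C)(C)[Si](C)(C)OCCCCCCCCCCCCC[Mg]Br | intermediate
6 | {13-[(tert-butyldimethylsilyl)oxy]tridecyl}zinc chloride | CC(C)(C)[Si](C)(C)OCCCCCCCCCCCCC[Zn]Cl | intermediate
7 | potassium hydrogen (2R,3S)-isocitrate (monopotassium (1R,2S)-1-hydroxypropane-1,2,3-tricarboxylate) | OC(=O)C[C@H](C(=O)O)[C@@H](O)C(=O)[O-].[K+] | starting material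
8 | (2R,3S)-5-oxotetrahydrofuran-2,3-dicarboxylic acid (cis; formed in the flask) | O=C1C[C@H](C(=O)O)[C@@H](O1)C(=O)O | intermediate
9 | (3aS,6aR)-tetrahydrofuro[3,4-b]furan-2,4,6-trione (cis-fused) | O=C1C[C@@H]2C(=O)OC(=O)[C@@H]2O1 | intermediate
10 | (2R,3S)-2-[(benzyloxy)carbonyl]-5-oxotetrahydrofuran-3-carboxylic acid (cis) | O=C1C[C@H](C(=O)O)[C@@H](O1)C(=O)OCc1ccccc1 | intermediate
11 | 2-benzyl 3-tert-butyl (2R,3S)-5-oxotetrahydrofuran-2,3-dicarboxylate (cis) | O=C1C[C@H](C(=O)OC(C)(C)C)[C@@H](O1)C(=O)OCc1ccccc1 | intermediate
12 | (2R,3S)-3-(tert-butoxycarbonyl)-5-oxotetrahydrofuran-2-carboxylic acid (cis) | O=C1C[C@H](C(=O)OC(C)(C)C)[C@@H](O1)C(=O)O | intermediate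
13 | N-hydroxyphthalimide | ON1C(=O)c2ccccc2C1=O | starting material
14 | 3-tert-butyl 2-(1,3-dioxoisoindolin-2-yl) (2R,3S)-5-oxotetrahydrofuran-2,3-dicarboxylate (cis) | O=C1C[C@H](C(=O)OC(C)(C)C)[C@@H](O1)C(=O)ON2C(=O)c3ccccc3C2=O | intermediate
15 | tert-butyl (2R,3S)-2-{13-[(tert-butyldimethylsilyl)oxy]tridecyl}-5-oxotetrahydrofuran-3-carboxylate (trans) | O=C1C[C@H](C(=O)OC(C)(C)C)[C@@H](CCCCCCCCCCCCCO[Si](C)(C)C(C)(C)C)O1 | intermediate
16 | (2R,3S)-2-(13-hydroxytridecyl)-5-oxotetrahydrofuran-3-carboxylic acid (trans) | O=C1C[C@H](C(=O)O)[C@@H](CCCCCCCCCCCCCO)O1 | intermediate
17 | (2R,3S)-2-(13-hydroxytridecyl)-5-oxotetrahydrofuran-3,4-dicarboxylic acid (C4 of this numbering unassigned; formed in the flask) | O=C1C(C(=O)O)[C@H](C(=O)O)[C@@H](CCCCCCCCCCCCCO)O1 | intermediate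
18 | (2R,3S)-2-(13-hydroxytridecyl)-4-methylidene-5-oxotetrahydrofuran-3-carboxylic acid | C=C1C(=O)O[C@H](CCCCCCCCCCCCCO)[C@H]1C(=O)O | intermediate
19 | (2R,3S)-2-(13-acetoxytridecyl)-4-methylidene-5-oxotetrahydrofuran-3-carboxylic acid | C=C1C(=O)O[C@H](CCCCCCCCCCCCCOC(C)=O)[C@H]1C(=O)O | target

## Step count and least certain steps

Total step count: 13. Longest linear sequence: 9 steps (steps 5 to 13, from 7 to 19); the chain branch adds steps 1 to 4.

Step 10 (key step). What may go wrong is slow alkyl transfer from the alkylzinc chloride to nickel, so that the C5 radical is reduced or the C5 nickel alkyl loses the C4 hydrogen by beta-hydride elimination, and incomplete facial selectivity in the capture of the radical. The fallback replaces the redox-active ester and the organozinc reagent by metallaphotoredox decarboxylative coupling of the free acid. It sets out from 12 and 4: Ir[dF(CF3)ppy]2(dtbbpy)PF6, NiCl2(glyme), 4,4'-dimethoxy-2,2'-bipyridine, Cs2CO3, MeCN/H2O, blue light. The carboxylate of 12 is oxidised by the excited photocatalyst and loses CO2 to the same C5 radical, which is captured by the alkylnickel bromide formed by oxidative addition of 4. It comes back to the route at 15, and steps 4 and 9 are then not needed. No compound outside the list is required (F0).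

Step 6. What may go wrong is attack of the alcohol at the C4-side carbonyl, or sluggish uncatalysed alcoholysis. The fallback selects by acidity and not by carbonyl electrophilicity. It sets out from 8, isolated after the lactonisation stage of step 5. One equivalent of CsHCO3 in DMF should ionise mainly the stronger, alpha-oxy C5 carboxyl, and BnBr alkylates that carboxylate. Doubly alkylated material stays in the organic phase when the mono-ester is extracted into bicarbonate. The fallback comes back to the route at 10. No compound outside the list is required (F0).

Step 12. What may go wrong is incomplete carboxylation at C3, loss of CO2 from 17 before the Mannich stage, or oligomer formation by attack of the chain alkoxide on the lactone of another molecule at 130 °C. The fallback replaces carboxylation by a low-temperature enolate Mannich sequence and sets out from 16: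
- LiN(SiMe3)2 (3.3 equiv), THF, -78 °C, gives the alkoxide-carboxylate-lactone enolate, and dimethylmethylideneammonium iodide then gives the Mannich base (2R,3S)-4-[(dimethylamino)methyl]-2-(13-hydroxytridecyl)-5-oxotetrahydrofuran-3-carboxylic acid F1.
- MeI in MeOH gives the quaternary salt {[(2R,3S)-3-carboxy-2-(13-hydroxytridecyl)-5-oxotetrahydrofuran-4-yl]methyl}trimethylammonium iodide F2.
- Aqueous NaHCO3 brings about beta-elimination, and the fallback comes back to the route at 18.

Step 13. What may go wrong is migration of the exocyclic double bond into the ring, or slow enzymatic acyl transfer on a substrate that carries a free carboxylic acid. The fallback masks the alkene during a conventional acetylation and sets out from 18: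
- Conjugate addition of PhSeNa (from (PhSe)2 and NaBH4, EtOH) gives (2R,3S)-2-(13-hydroxytridecyl)-5-oxo-4-[(phenylselanyl)methyl]tetrahydrofuran-3-carboxylic acid F3.
- Ac2O and pyridine, with aqueous hydrolysis of the mixed anhydride, give (2R,3S)-2-(13-acetoxytridecyl)-5-oxo-4-[(phenylselanyl)methyl]tetrahydrofuran-3-carboxylic acid F4.
- H2O2 in THF, 0 °C to rt, oxidises selenium, and syn-elimination of the selenoxide restores the exocyclic methylene. The fallback comes back to the route at 19.

## Further compounds

F0 | step 10 | none | none
F0 | step 6 | none | none
F1 | step 12 | (2R,3S)-4-[(dimethylamino)methyl]-2-(13-hydroxytridecyl)-5-oxotetrahydrofuran-3-carboxylic acid (C4 epimers) | O=C1C(CN(C)C)[C@H](C(=O)O)[C@@H](CCCCCCCCCCCCCO)O1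
F2 | step 12 | {[(2R,3S)-3-carboxy-2-(13-hydroxytridecyl)-5-oxotetrahydrofuran-4-yl]methyl}trimethylammonium iodide (C4 epimers) | O=C1C(C[N+](C)(C)C)[C@H](C(=O)O)[C@@H](CCCCCCCCCCCCCO)O1.[I-]
F3 | step 13 | (2R,3S)-2-(13-hydroxytridecyl)-5-oxo-4-[(phenylselanyl)methyl]tetrahydrofuran-3-carboxylic acid (C4 epimers) | O=C1C(C[Se]c2ccccc2)[C@H](C(=O)O)[C@@H](CCCCCCCCCCCCCO)O1
F4 | step 13 | (2R,3S)-2-(13-acetoxytridecyl)-5-oxo-4-[(phenylselanyl)methyl]tetrahydrofuran-3-carboxylic acid (C4 epimers) | O=C1C(C[Se]c2ccccc2)[C@H](C(=O)O)[C@@H](CCCCCCCCCCCCCOC(C)=O)O1
A1 | alternative 1 | (2R,3S)-2-allyl-5-oxotetrahydrofuran-3-carbaldehyde | O=C1C[C@H](C=O)[C@@H](CC=C)O1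
A2 | alternative 1 | ethyl 2-(1-hydroxybut-3-en-1-yl)-3-[(methoxyoxalyl)oxy]cyclopropane-1-carboxylate (oxalyloxy and hydroxybutenyl groups cis, ester trans; single enantiomer as drawn) | CCOC(=O)[C@H]1[C@H](OC(=O)C(=O)OC)[C@@H]1[C@H](O)CC=C
A3 | alternative 1 | dodec-11-en-1-yl acetate | C=CCCCCCCCCCCOC(C)=O
A4 | alternative 2 | [(2R,3R)-2-(13-acetoxytridecyl)-4-methylidenetetrahydrofuran-3-yl]methanol | C=C1CO[C@H](CCCCCCCCCCCCCOC(C)=O)[C@H]1CO
A5 | alternative 2 | (14R)-14-[(2R)-oxiran-2-yl]-14-(prop-2-yn-1-yloxy)tetradecyl acetate (the epoxide carbon becomes the radical centre, so its epimer would serve equally) | C#CCO[C@H](CCCCCCCCCCCCCOC(C)=O)[C@H]1CO1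
A6 | alternative 3 | (4R,5R)-5-(13-acetoxytridecyl)-4-{[(tert-butyldimethylsilyl)oxy]methyl}-3-methylidenedihydrofuran-2(3H)-one | C=C1C(=O)O[C@H](CCCCCCCCCCCCCOC(C)=O)[C@H]1CO[Si](C)(C)C(C)(C)C
A7 | alternative 3 | O-[(3R,4R)-17-acetoxy-3-{[(tert-butyldimethylsilyl)oxy]methyl}heptadec-1-yn-4-yl] Se-phenyl carbonoselenoate | C#C[C@H](CO[Si](C)(C)C(C)(C)C)[C@@H](CCCCCCCCCCCCCOC(C)=O)OC(=O)[Se]c1ccccc1
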